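## Retrosynthetic overview

- The target is the meso 3,3'-biflavanone with both rings C 2,3-trans; the last step is hydrogenolysis of its tetra-O-benzyl ether.
- Key disconnection, two-directional: in each pyranone ring C the C4–C4a bond and the C2–C3 bond are cut together (retro-[4+2]). This gives two O-aryl oxocarbenium ions (ring A–O1=C2H–ring B) and the four-carbon unit C4–C3–C3'–C4' as 1,1,4,4-tetramethoxybuta-1,3-diene, a bis(ketene acetal) of succinic acid.
- Enabling feature: C4–C3–C3'–C4' is a succinyl (1,4-dicarbonyl) unit whose central bond C3–C3' lies on the symmetry element of the meso compound, so C3/C3' are nucleophilic ketene-acetal carbons and C4/C4' latent dimethoxycarbenium carbons. C2 sits between O1 and the p-oxygenated ring B (stabilised cation), and C4a of ring A is para to the 7-oxygen and ortho to O1 (nucleophilic arene carbon).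
- Ring order: rings A and B are bought; the two rings C form last, one after the other in one flask. The diene comes from succinonitrile via the bis-orthoester; the cation precursor from 4-(benzyloxy)benzaldehyde, benzotriazole and 3-(benzyloxy)phenol.

Key step: step 6

Remark: the descriptors (2S,3R,2'R,3'S) describe an achiral meso compound (mirror-image halves, each 2,3-trans), so racemic intermediates suffice and only relative configuration has to be controlled; the diene is made because it is not assumed to be purchasable.

## Route

Step 1
Reactants: 1 succinonitrile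
Product: 2 dimethyl butanediimidate dihydrochloride
Conditions: HCl (g), MeOH (2.2 equiv), Et2O, 0 °C
Reagents that add atoms: methanol (CO); hydrogen chloride (Cl)
Why: HCl-activated nitriles add methanol to give imidate hydrochlorides (Pinner reaction), and the dihydrochloride keeps both nitrogens protonated so that the 1,4-related imidates cannot cyclise.

Step 2
Reactants: 2 dimethyl butanediimidate dihydrochloride
Product: 3 1,1,1,4,4,4-hexamethoxybutane
Conditions: MeOH (excess), Et2O, 23 °C; filter, distil
Reagents that add atoms: methanol (CO)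
Why: Imidate hydrochlorides are converted by excess dry methanol into orthoesters with loss of ammonium chloride (Pinner orthoester synthesis), and both ends react alike.

Step 3
Reactants: 3 1,1,1,4,4,4-hexamethoxybutane
Product: 4 1,1,4,4-tetramethoxybuta-1,3-diene
Conditions: Me3SiOTf (2.2 equiv), iPr2NEt (2.6 equiv), CH2Cl2, −20 → 23 °C; distil
Reagents that add atoms: none
Why: Me3SiOTf ionises one methoxy group of each orthoester to a dimethoxycarbenium ion, which the hindered amine deprotonates at the α-carbon (Lewis-acid/amine dealcoholation of an orthoester to a ketene acetal, the orthoester counterpart of the acetal-to-enol-ether elimination), and the conjugated bis(ketene acetal) is the expected end point.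

Step 4
Reactants: 5 4-(benzyloxy)benzaldehyde; 6 1H-benzotriazole
Product: 8 racemic 1-{[4-(benzyloxy)phenyl](chloro)methyl}-1H-benzotriazole, via hemiaminal 7 (not isolated)
Conditions: SOCl2 (1.5 equiv), toluene, 23 → 60 °C; evaporate
Reagents that add atoms: thionyl chloride (O=S(Cl)Cl)
Why: Benzotriazole adds reversibly to the aldehyde to give hemiaminal 7 and thionyl chloride exchanges its hydroxyl for chloride (benzotriazole–aldehyde–SOCl2 condensation to a 1-(α-chloroalkyl)benzotriazole); the new stereocentre is racemic and is erased in step 6.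

Step 5
Reactants: 8 racemic 1-{[4-(benzyloxy)phenyl](chloro)methyl}-1H-benzotriazole; 9 3-(benzyloxy)phenol
Product: 10 racemic 1-{[3-(benzyloxy)phenoxy][4-(benzyloxy)phenyl]methyl}-1H-benzotriazole
Conditions: K2CO3, MeCN, 0 → 23 °C
Reagents that add atoms: none
Why: The chloride, labilised by the benzotriazolyl nitrogen and the p-alkoxyphenyl group, is displaced by the phenoxide at oxygen under mild base (Williamson-type O-alkylation to an N,O-acetal); the product should ionise towards the O-aryl oxocarbenium ion because benzotriazolide is the better leaving group and the poorer donor.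

Step 6
Reactants: 10 racemic 1-{[3-(benzyloxy)phenoxy][4-(benzyloxy)phenyl]methyl}-1H-benzotriazole (2.2 equiv); 4 1,1,4,4-tetramethoxybuta-1,3-diene
Product: 14 meso-(2S,3R,2'R,3'S)-7,7'-bis(benzyloxy)-2,2'-bis[4-(benzyloxy)phenyl]-3,3'-bichromane-4,4'-dione, via oxocarbenium triflate 11 (not isolated), via mono-annulated ketene acetal 12 (not isolated), via bis(dimethyl ketal) 13 (not isolated)
Conditions: Me3SiOTf (2.5 equiv), 2,6-di-tert-butyl-4-methylpyridine (2.5 equiv), CH2Cl2, −78 → −20 °C; then 1 M HCl, THF, 23 °C
Reagents that add atoms: water (O)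
Why: Proposed new method: Me3SiOTf strips the benzotriazolyl group from 10 to give the O-aryl oxocarbenium ion 11; its benzylic carbon is attacked by the inner carbon of one ketene acetal unit of 4 (Mukaiyama-type addition), the resulting dimethoxycarbenium ion is captured by the ring-A carbon para to the benzyloxy group (orthoester-type Friedel–Crafts alkylation, proton taken up by the hindered pyridine) to give 12, the same two events repeat on the second ketene acetal unit to give 13, and aqueous acid unveils both ketones. The closest known reaction type is the oxa-Povarov reaction, the stepwise cationic [4+2] annulation of O-aryl oxocarbenium ions with alkenes to chromans, together with the Lewis-acid substitution of α-benzotriazolyl ethers by silyl ketene acetals; new is a ketene O,O-acetal as the two-carbon partner, which delivers C4 at the ketone oxidation level, and its twofold use on one diene. Each ring C closes by a 6-exo-trig Friedel–Crafts attack of the arene on the dimethoxycarbenium carbon, so that each ring is the formal [4+2] adduct of a 2-oxadiene cation (C4a=C8a–O1=C2) and a C3=C4 ketene acetal. The two carbons next to the carbonyl groups are epimerisable and should settle during the acidic hydrolysis with both substituents of each ring C equatorial (2,3-trans); the relative configuration of the two aryl-bearing carbons is fixed in the second annulation, where allylic 1,3-strain in 12 holds the ring C–H bond in the plane of the remaining ketene acetal and the second cation should approach anti to the aryl-bearing ring carbon, which with like 2,3-topicity in both annulations leads to the meso series. The step needs attack at the inner diene carbons (secured by the two methoxy groups on each terminal carbon), ring closure para to the benzyloxy group and not between the two ring-A oxygens (secured by the 1,3-dioxygenation pattern and by sterics) and unlike topicity of the two annulations (secured only by the strain argument above). Any C2-symmetric diastereomer would be separated at the stage of 14.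

Step 7
Reactants: 14 meso-(2S,3R,2'R,3'S)-7,7'-bis(benzyloxy)-2,2'-bis[4-(benzyloxy)phenyl]-3,3'-bichromane-4,4'-dione
Product: 15 meso-(2S,3R,2'R,3'S)-7,7'-dihydroxy-2,2'-bis(4-hydroxyphenyl)-3,3'-bichromane-4,4'-dione (target)
Conditions: H2 (1 atm), Pd/C (10% palladium on carbon), EtOAc–MeOH, 23 °C
Reagents that add atoms: none
Why: Hydrogenolysis of benzyl aryl ethers over Pd/C is neutral, so the aryl ketones and the four stereocentres, two of them α to carbonyl groups, should be untouched.

## Compound list

1 | succinonitrile | N#CCCC#N | starting material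
2 | dimethyl butanediimidate dihydrochloride | COC(=[NH2+])CCC(=[NH2+])OC.[Cl-].[Cl-] | intermediate
3 | 1,1,1,4,4,4-hexamethoxybutane | COC(OC)(OC)CCC(OC)(OC)OC | intermediate
4 | 1,1,4,4-tetramethoxybuta-1,3-diene | COC(OC)=CC=C(OC)OC | intermediate
5 | 4-(benzyloxy)benzaldehyde | O=Cc1ccc(OCc2ccccc2)cc1 | starting material
6 | 1H-benzotriazole | c1ccc2[nH]nnc2c1 | starting material
7 | racemic (1H-benzotriazol-1-yl)[4-(benzyloxy)phenyl]methanol (hemiaminal, not isolated) | OC(c1ccc(OCc2ccccc2)cc1)n1nnc2ccccc21 | intermediate
8 | racemic 1-{[4-(benzyloxy)phenyl](chloro)methyl}-1H-benzotriazole | ClC(c1ccc(OCc2ccccc2)cc1)n1nnc2ccccc21 | intermediate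
9 | 3-(benzyloxy)phenol | Oc1cccc(OCc2ccccc2)c1 | starting material
10 | racemic 1-{[3-(benzyloxy)phenoxy][4-(benzyloxy)phenyl]methyl}-1H-benzotriazole | c1ccc(COc2ccc(C(Oc3cccc(OCc4ccccc4)c3)n3nnc4ccccc43)cc2)cc1 | intermediate
11 | (E)-[3-(benzyloxy)phenyl][4-(benzyloxy)benzylidene]oxonium triflate (not isolated) | c1ccc(COc2ccc(/C=[O+]/c3cccc(OCc4ccccc4)c3)cc2)cc1.[O-]S(=O)(=O)C(F)(F)F | intermediate
12 | racemic trans-(2S,3R)-7-(benzyloxy)-2-[4-(benzyloxy)phenyl]-3-(2,2-dimethoxyethenyl)-4,4-dimethoxychromane (one enantiomer drawn, not isolated) | COC1(OC)c2ccc(OCc3ccccc3)cc2O[C@H](c2ccc(OCc3ccccc3)cc2)[C@H]1C=C(OC)OC | intermediate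
13 | meso-(2S,3R,2'R,3'S)-7,7'-bis(benzyloxy)-2,2'-bis[4-(benzyloxy)phenyl]-4,4,4',4'-tetramethoxy-3,3'-bichromane (drawn as the expected 2,3-trans isomer, not isolated) | COC1(OC)c2ccc(OCc3ccccc3)cc2O[C@H](c2ccc(OCc3ccccc3)cc2)[C@H]1[C@@H]1C(OC)(OC)c2ccc(OCc3ccccc3)cc2O[C@H]1c1ccc(OCc2ccccc2)cc1 | intermediate
14 | meso-(2S,3R,2'R,3'S)-7,7'-bis(benzyloxy)-2,2'-bis[4-(benzyloxy)phenyl]-3,3'-bichromane-4,4'-dione | O=C1c2ccc(OCc3ccccc3)cc2O[C@H](c2ccc(OCc3ccccc3)cc2)[C@H]1[C@@H]1C(=O)c2ccc(OCc3ccccc3)cc2O[C@H]1c1ccc(OCc2ccccc2)cc1 | intermediate
15 | meso-(2S,3R,2'R,3'S)-7,7'-dihydroxy-2,2'-bis(4-hydroxyphenyl)-3,3'-bichromane-4,4'-dione | O=C1c2ccc(O)cc2O[C@H](c2ccc(O)cc2)[C@H]1[C@@H]1C(=O)c2ccc(O)cc2O[C@H]1c1ccc(O)cc1 | target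

## Step count and risks

Total step count: 7. Longest linear sequence: 5 steps (steps 1, 2, 3, 6, 7).

Steps most likely to fail:

1. Step 6. Three processes threaten it:
   - the dimethoxycarbenium ion may be intercepted before ring closure (O-demethylation to the methyl ester by triflate or silylated benzotriazole);
   - the ketene acetal may be protonated;
   - the two annulations may proceed with unselective relative topicity, so that the C2-symmetric series competes with the meso series.

   Fallback with known chemistry, setting out from 5 and coming back at 14. Claisen–Schmidt condensation of 5 with purchased 1-[4-(benzyloxy)-2-hydroxyphenyl]ethanone (CC(=O)c1ccc(OCc2ccccc2)cc1O; KOH, EtOH, 23 °C) would give (E)-1-[4-(benzyloxy)-2-hydroxyphenyl]-3-[4-(benzyloxy)phenyl]prop-2-en-1-one F1. Oxa-Michael ring closure (NaOAc, EtOH, reflux) would give racemic 7-(benzyloxy)-2-[4-(benzyloxy)phenyl]chroman-4-one F2. Oxidative homocoupling of its lithium enolate (LiN(SiMe3)2, THF, −78 °C, then CuCl2, divalent copper) would join the two α-carbons and return to 14 after equilibration of the α-centres and separation from the C2-symmetric isomer. That isomer could be returned by base equilibration (DBU) through reversible oxa-Michael opening of ring C.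

2. Step 3. The dimethoxycarbenium ion may be O-demethylated to the ester instead of losing the α-proton, or the 1,4-related cation and orthoester may close to a 2,5-dimethoxyfuran.

   Fallback setting out from 10 and coming back at 14, in which the O,O-ketene acetal is given up. Dimethyl succinate (COC(=O)CCC(=O)OC) would be converted with LiN(iPr)2 and Me3SiCl (THF, −78 °C) into 1,4-dimethoxy-1,4-bis(trimethylsilyloxy)buta-1,3-diene F3. ZnBr2-promoted twofold substitution of the benzotriazolyl group of 10 by F3 (Mukaiyama-type addition to the oxocarbenium ion) would give dimethyl 2,3-bis{[3-(benzyloxy)phenoxy][4-(benzyloxy)phenyl]methyl}butanedioate F4. Saponification (LiOH, THF–H2O) would give 2,3-bis{[3-(benzyloxy)phenoxy][4-(benzyloxy)phenyl]methyl}butanedioic acid F5. Twofold intramolecular Friedel–Crafts acylation ((CF3CO)2O, CH2Cl2, 0 °C) would close both rings C and return to 14 after equilibration of the α-centres and separation.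

3. Step 5. The ambident phenoxide may be alkylated at carbon, or the N,O-acetal may re-ionise and shift from oxygen to carbon during isolation.

   Fallback setting out from 5 and coming back at 11 within step 6. 5 would be converted (HC(OMe)3, cat. TsOH, MeOH) into 1-(benzyloxy)-4-(dimethoxymethyl)benzene F6. Acetyl chloride would give racemic 1-(benzyloxy)-4-[chloro(methoxy)methyl]benzene F7. O-alkylation of 9 with this harder α-chloro ether (iPr2NEt, CH2Cl2, 0 °C) would give the racemic mixed acetal 1-(benzyloxy)-3-{[4-(benzyloxy)phenyl](methoxy)methoxy}benzene F8. Me3SiOTf would ionise F8 by loss of the more basic methoxy group to the oxocarbenium triflate 11, where the route continues in step 6.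

Further compounds
F1 | step 6 | (E)-1-[4-(benzyloxy)-2-hydroxyphenyl]-3-[4-(benzyloxy)phenyl]prop-2-en-1-one | O=C(/C=C/c1ccc(OCc2ccccc2)cc1)c1ccc(OCc2ccccc2)cc1O
F2 | step 6 | racemic 7-(benzyloxy)-2-[4-(benzyloxy)phenyl]chroman-4-one | O=C1CC(c2ccc(OCc3ccccc3)cc2)Oc2cc(OCc3ccccc3)ccc21
F3 | step 3 | 1,4-dimethoxy-1,4-bis(trimethylsilyloxy)buta-1,3-diene (mixture of double-bond isomers) | COC(O[Si](C)(C)C)=CC=C(OC)O[Si](C)(C)C
F4 | step 3 | dimethyl 2,3-bis{[3-(benzyloxy)phenoxy][4-(benzyloxy)phenyl]methyl}butanedioate (mixture of diastereomers) | COC(=O)C(C(Oc1cccc(OCc2ccccc2)c1)c1ccc(OCc2ccccc2)cc1)C(C(Oc1cccc(OCc2ccccc2)c1)c1ccc(OCc2ccccc2)cc1)C(=O)OC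
F5 | step 3 | 2,3-bis{[3-(benzyloxy)phenoxy][4-(benzyloxy)phenyl]methyl}butanedioic acid (mixture of diastereomers) | OC(=O)C(C(Oc1cccc(OCc2ccccc2)c1)c1ccc(OCc2ccccc2)cc1)C(C(Oc1cccc(OCc2ccccc2)c1)c1ccc(OCc2ccccc2)cc1)C(=O)O
F6 | step 5 | 1-(benzyloxy)-4-(dimethoxymethyl)benzene | COC(OC)c1ccc(OCc2ccccc2)cc1
F7 | step 5 | racemic 1-(benzyloxy)-4-[chloro(methoxy)methyl]benzene | COC(Cl)c1ccc(OCc2ccccc2)cc1
F8 | step 5 | racemic 1-(benzyloxy)-3-{[4-(benzyloxy)phenyl](methoxy)methoxy}benzene | COC(Oc1cccc(OCc2ccccc2)c1)c1ccc(OCc2ccccc2)cc1
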